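**Plan**

1. Locants: macrolactone O1, C2 (lactone C=O), C3, C4 (CH–O), C5, C6, C7 (ketone), C8, C9, C10 (CH–CH3); Cα is the furyl-bearing carbon of the γ-lactone. Enabling feature: C2 and C7 are 1,6-related carbonyl carbons with O1 on C2, so a C2=C7 bond folds the decanolide into a 2-methylhexahydrochromene (dihydropyran O1/C2/C7–C10 sharing an enol-ether bond with cyclohexene C2–C7) that carries the C4–C5 γ-lactone cis-fused.
2. Retrosynthetic cuts, in order: O–Si; the C2 and C7 carbonyls back to the C2=C7 alkene; Cα–H; lactone O–C4 and O1–C2 (to an enone acid); C5–Cα (enolate plus nitroalkene); C7–C8 (enolate plus iodide); on the furan the two ring–CH2 and ring–CH bonds.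
3. Forward ring order: bought carbocycle, then dihydropyran (bicyclic vinylogous ester), then the furylacetic acid arm at C5, then the γ-lactone with the pyran re-formed as the tetrasubstituted enol ether, then the ten-membered ring by scission of the shared C2=C7 bond.
4. Stereochemistry: C10 and the side-chain carbinol both come from (R)-butane-1,3-diol through one iodide. C10 sets C7 and C7 sets C5 by equilibration; C5 sets C4 (cis lactone fusion) and Cα (convex-face protonation); C7 is then destroyed.

Key step: step 16

Remark: (R)-butane-1,3-diol, 3-ethoxycyclohex-2-en-1-one, furan and nitromethane are taken as commercial. TBS = tert-butyldimethylsilyl. In the Why lines the locants C2–C10 and Cα are those of the macrolactone, also for precursors; systematic names use their own numbering. Mixtures at centres that are corrected or erased later are carried forward and are marked as such.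

**Route**

Step 1
Reactants: 1 (R)-butane-1,3-diol
Product: 2 (R)-3-hydroxybutyl 4-methylbenzenesulfonate
Conditions: TsCl (1.05 equiv), Et3N, DMAP (cat.), CH2Cl2, −20 → 0 °C
Reagents that add atoms: p-toluenesulfonyl chloride, Cc1ccc(cc1)S(=O)(=O)Cl
Why: Chemoselective monosulfonylation of a 1,3-diol, since the unhindered primary hydroxyl reacts much faster than the secondary one at low temperature and the carbinol centre is not involved.

Step 2
Reactants: 2 (R)-3-hydroxybutyl 4-methylbenzenesulfonate
Product: 3 (R)-3-[(tert-butyldimethylsilyl)oxy]butyl 4-methylbenzenesulfonate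
Conditions: TBSCl, imidazole, DMF, rt
Reagents that add atoms: tert-butyldimethylsilyl chloride, CC(C)(C)[Si](C)(C)Cl
Why: Standard imidazole-promoted silylation of the secondary alcohol; the TBS ether tolerates organolithium reagents and can later be removed by aqueous acid (step 5) or by fluoride (step 17).

Step 3
Reactants: 3 (R)-3-[(tert-butyldimethylsilyl)oxy]butyl 4-methylbenzenesulfonate
Product: 4 (R)-tert-butyl[(4-iodobutan-2-yl)oxy]dimethylsilane
Conditions: NaI, NaHCO3, acetone, reflux
Reagents that add atoms: sodium iodide, [Na+].[I-]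
Why: Finkelstein SN2 displacement of the primary tosylate, driven by precipitation of sodium tosylate, gives the alkylating agent used for both carbinol-bearing chains without touching the stereocentre.

Step 4
Reactants: 5 3-ethoxycyclohex-2-en-1-one; 4 (R)-tert-butyl[(4-iodobutan-2-yl)oxy]dimethylsilane
Product: 7 6-{(3R)-3-[(tert-butyldimethylsilyl)oxy]butyl}-3-ethoxycyclohex-2-en-1-one (both C6 epimers), via lithium enolate 6 (not isolated)
Conditions: LiN(i-Pr)2 (LDA), THF, −78 °C; then 4, DMPU, −78 → 0 °C
Reagents that add atoms: none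
Why: Stork–Danheiser alkylation, in which LDA removes the α′ proton of the vinylogous ester kinetically and the enolate is alkylated by the primary iodide to form C7–C8; the new ring centre is formed as a mixture and is equilibrated in step 6.

Step 5
Reactants: 7 6-{(3R)-3-[(tert-butyldimethylsilyl)oxy]butyl}-3-ethoxycyclohex-2-en-1-one
Product: 8 4-[(3R)-3-hydroxybutyl]cyclohexane-1,3-dione
Conditions: 2 M aq. HCl, THF, rt
Reagents that add atoms: water, O
Why: Aqueous acid hydrolyses the enol ether of the vinylogous ester and cleaves the secondary silyl ether in the same operation, unmasking the 1,3-dione and the C10 hydroxyl needed for ring closure.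

Step 6
Reactants: 8 4-[(3R)-3-hydroxybutyl]cyclohexane-1,3-dione
Product: 9 (2R,4aS)-2-methyl-2,3,4,4a,5,6-hexahydro-7H-chromen-7-one
Conditions: TsOH·H2O (cat.), toluene, reflux, Dean–Stark trap; chromatography
Reagents that add atoms: none
Why: Acid-catalysed dehydrative vinylogous ester formation from a 1,3-dione and an alcohol, here as a six-membered ring closure onto the only carbonyl within reach (C2), leaving C4 as the ketone; C7 epimerises through the dione enol, so the isomer with equatorial methyl (H-7 cis to the C10 methyl) should dominate and the minor epimer is removed.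

Step 7
Reactants: 10 furan; 4 (R)-tert-butyl[(4-iodobutan-2-yl)oxy]dimethylsilane
Product: 12 (R)-tert-butyl{[4-(furan-2-yl)butan-2-yl]oxy}dimethylsilane, via 2-lithiofuran 11 (not isolated)
Conditions: n-BuLi, THF, 0 °C → rt; then 4, 0 °C → rt
Reagents that add atoms: none
Why: α-Lithiation of furan and SN2 alkylation of the 2-furyllithium by the primary iodide, a standard entry to 2-alkylfurans.

Step 8
Reactants: 12 (R)-tert-butyl{[4-(furan-2-yl)butan-2-yl]oxy}dimethylsilane
Product: 14 5-{(3R)-3-[(tert-butyldimethylsilyl)oxy]butyl}furan-2-carbaldehyde, via 5-lithiofuran 13 (not isolated)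
Conditions: n-BuLi, THF, 0 °C → rt; then DMF, −78 °C → rt; H2O
Reagents that add atoms: N,N-dimethylformamide, CN(C)C=O
Why: The ring oxygen directs lithiation of the 2-alkylfuran to the free α-position, and trapping with DMF (formylation of an aryllithium) installs the carbon that becomes Cα.

Step 9
Reactants: 14 5-{(3R)-3-[(tert-butyldimethylsilyl)oxy]butyl}furan-2-carbaldehyde; 15 nitromethane
Product: 17 (R)-tert-butyldimethyl({4-[5-((E)-2-nitroethenyl)furan-2-yl]butan-2-yl}oxy)silane, via nitro aldol 16 (not isolated)
Conditions: NH4OAc (cat.), MeNO2 (solvent), 90 °C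
Reagents that add atoms: none
Why: Henry (nitroaldol) condensation of the heteroaromatic aldehyde with dehydration in the flask gives the conjugated nitroalkene as the thermodynamically preferred E isomer under conditions a silyl ether tolerates.

Step 10
Reactants: 9 (2R,4aS)-2-methyl-2,3,4,4a,5,6-hexahydro-7H-chromen-7-one; 17 (R)-tert-butyldimethyl({4-[5-((E)-2-nitroethenyl)furan-2-yl]butan-2-yl}oxy)silane
Product: 20 (2R,4aS)-6-[1-(5-{(3R)-3-[(tert-butyldimethylsilyl)oxy]butyl}furan-2-yl)-2-nitroethyl]-2-methyl-2,3,4,4a,5,6-hexahydro-7H-chromen-7-one (epimers at ring C6 and at the furyl carbon), via lithium dienolate 18 (not isolated), via lithium nitronate 19 (not isolated)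
Conditions: LDA, THF, −78 °C; then 17, THF, −78 °C; AcOH, −78 °C
Reagents that add atoms: none
Why: Kinetic α′ deprotonation at C5 and Michael addition of the lithium enolate to the nitroalkene β-carbon (conjugate addition of ketone enolates to nitroolefins) forms C5–Cα; axial attack may favour the C5 epimer that is corrected in step 12, and Cα is left uncontrolled because it is reset in step 15.

Step 11
Reactants: 20 nitro ketone (epimers at C5 and Cα)
Product: 21 2-(5-{(3R)-3-[(tert-butyldimethylsilyl)oxy]butyl}furan-2-yl)-2-[(2R,4aS)-2-methyl-7-oxo-2,3,4,4a,5,6-hexahydro-7H-chromen-6-yl]acetic acid (epimers at ring C6 and at the furyl carbon)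
Conditions: NaNO2, AcOH, DMSO, 35 °C
Reagents that add atoms: sodium nitrite, [Na+].[O-]N=O; water, O
Why: Direct conversion of a primary nitroalkane into a carboxylic acid by nitrosation of the nitronate (nitrolic acid, then nitrile oxide and hydroxamic acid), a weakly acidic, non-oxidising protocol that should spare the furan, the vinylogous ester and the silyl ether.

Step 12
Reactants: 21 keto acid (epimers at C5 and Cα)
Product: 22 2-(5-{(3R)-3-[(tert-butyldimethylsilyl)oxy]butyl}furan-2-yl)-2-[(2R,4aS,6S)-2-methyl-7-oxo-2,3,4,4a,5,6-hexahydro-7H-chromen-6-yl]acetic acid (both epimers at the furyl carbon)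
Conditions: NaOMe, MeOH, rt → 40 °C; then AcOH; chromatography
Reagents that add atoms: none
Why: Alkoxide-mediated thermodynamic epimerisation through the ketone enolate should move the C5 substituent to the equatorial position (H-5 cis to H-7), while C7 re-equilibrates through the dienolate to the same preferred arrangement and Cα, α to a carboxylate, is not deprotonated; minor C5-epimeric acids are separated and can be resubmitted.

Step 13
Reactants: 22 keto acid with equatorial C5 side chain
Product: 24 2-(5-{(3R)-3-[(tert-butyldimethylsilyl)oxy]butyl}furan-2-yl)-2-{(1R)-5-[(3R)-3-hydroxybutyl]-4-oxocyclohex-2-en-1-yl}acetic acid (epimers at ring C5 and at the furyl carbon; used crude), via allylic alcohol 23 (not isolated)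
Conditions: NaBH4, CeCl3·7H2O, MeOH, −20 → 0 °C; then 10% aq. citric acid, THF, 0 °C → rt
Reagents that add atoms: water, O
Why: Luche 1,2-reduction of the vinylogous ester carbonyl followed by mild acid hydrolysis is the Stork–Danheiser enone transposition, giving the C2 ketone, the C3=C4 alkene and the free C10 hydroxyl while C5, no longer α to a carbonyl, keeps its configuration; any lactone 25 already formed here is the next intermediate anyway.

Step 14
Reactants: 24 enone acid
Product: 26 (3aS,7R,9aS)-3-(5-{(3R)-3-[(tert-butyldimethylsilyl)oxy]butyl}furan-2-yl)-7-methyl-3,3a,4,5,6,7,9,9a-octahydro-2H-furo[3,2-g]chromen-2-one (both C3 epimers), via hydroxy keto lactone 25 (not isolated)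
Conditions: camphor-10-sulfonic acid (10 mol %), 4 Å molecular sieves, benzene, 60 °C
Reagents that add atoms: none
Why: Acid-catalysed intramolecular oxa-Michael addition of the carboxylic acid to the enone β-carbon C4 (5-exo-trig) can only deliver oxygen on the face of the C5–Cα bond and so gives the cis-fused γ-lactone, after which the δ-hydroxy ketone cyclodehydrates to the preferred tetrasubstituted C2=C7 enol ether (the standard preparation of hexahydrochromenes), removing the C7 stereocentre and blocking retro-Michael opening.

Step 15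
Reactants: 26 tricyclic enol-ether lactone (Cα epimers)
Product: 28 (3S,3aS,7R,9aS)-3-(5-{(3R)-3-[(tert-butyldimethylsilyl)oxy]butyl}furan-2-yl)-7-methyl-3,3a,4,5,6,7,9,9a-octahydro-2H-furo[3,2-g]chromen-2-one (H-3, H-3a and H-9a all cis), via lithium lactone enolate 27 (not isolated)
Conditions: LiN(SiMe3)2, THF, −78 °C; then 2,6-di-tert-butyl-4-methylphenol, THF, −78 °C; H2O
Reagents that add atoms: none
Why: Both Cα epimers give the same lithium enolate, and its kinetic C-protonation by the hindered phenol should occur on the convex face of the cis-fused bicycle (the face of H-4 and H-5, anti to the C5–C6 bond), placing H-α cis to H-5 and the furyl on the concave face; the phenoxide formed is too weak a base to re-enolise the product.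

Step 16
Reactants: 28 all-cis tricyclic enol-ether lactone
Product: 30 cordycicadin B tert-butyldimethylsilyl ether ((4S,5S,10R)-7-oxo decanolide cis-fused at C4–C5 to the γ-lactone with (S)-Cα), via hydroxy hemiketal 29 (not isolated)
Conditions: OsO4 (5 mol %), NaIO4 (4 equiv), 2,6-lutidine (2 equiv), 1,4-dioxane/H2O (3:1), 0 °C → rt
Reagents that add atoms: osmium tetroxide, O=[Os](=O)(=O)=O; sodium periodate, [Na+].[O-]I(=O)(=O)=O; water, O
Why: OsO4 adds suprafacially to the electron-rich tetrasubstituted C2=C7 enol ether to give, after hydrolysis of the osmate ester, a cis α-hydroxy hemiketal whose cyclic periodate ester fragments the C2–C7 bond, so that C2 leaves as the lactone carbonyl still bonded to O1 and C7 as the ketone. The closest known reaction type is the Lemieux–Johnson cleavage of enol ethers, and more specifically the oxidative scission of the ring-fusion double bond of hexahydrochromenes to ten-membered 6-oxo lactones. The ten-membered ring is not closed end to end but arises by ring-expanding fragmentation: the bond shared by the dihydropyran and the cyclohexene is cut and their common perimeter becomes the decanolide, so no macrolactonisation has to be achieved. No stereocentre is created, because the two carbinol centres of the hemiketal are transient and the face of osmylation is irrelevant, and C4, C5, Cα and C10 pass through unchanged. The step needs selectivity for the enol ether over the 2,5-dialkylfuran, which the far higher reactivity of the only non-aromatic, oxygen-activated alkene toward OsO4 should secure; it needs the six-membered hemiketal to stay closed so that a lactone and not a seco acid is released; and it needs Cα and the β-acyloxy lactone to survive, for which the lutidine-buffered, near-neutral medium is chosen.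

Step 17
Reactants: 30 cordycicadin B tert-butyldimethylsilyl ether
Product: 31 cordycicadin B
Conditions: HF·pyridine, pyridine, THF, 0 °C → rt
Reagents that add atoms: none
Why: Desilylation of the secondary silyl ether with buffered HF·pyridine is non-basic, so the epimerisable Cα, the β-acyloxy lactone and the ketone should be untouched while the side-chain (R)-carbinol is liberated.

**Compound list**

1 | (R)-butane-1,3-diol | C[C@@H](O)CCO | starting material
2 | (R)-3-hydroxybutyl 4-methylbenzenesulfonate | C[C@@H](O)CCOS(=O)(=O)c1ccc(C)cc1 | intermediate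
3 | (R)-3-[(tert-butyldimethylsilyl)oxy]butyl 4-methylbenzenesulfonate | C[C@@H](O[Si](C)(C)C(C)(C)C)CCOS(=O)(=O)c1ccc(C)cc1 | intermediate
4 | (R)-tert-butyl[(4-iodobutan-2-yl)oxy]dimethylsilane | C[C@@H](O[Si](C)(C)C(C)(C)C)CCI | intermediate
5 | 3-ethoxycyclohex-2-en-1-one | CCOC1=CC(=O)CCC1 | starting material
6 | kinetic lithium enolate of 5 (lithium 5-ethoxycyclohexa-1,5-dien-1-olate) | CCOC1=CC(O[Li])=CCC1 | intermediate
7 | 6-{(3R)-3-[(tert-butyldimethylsilyl)oxy]butyl}-3-ethoxycyclohex-2-en-1-one, both C6 epimers | CCOC1=CC(=O)C(CC[C@@H](C)O[Si](C)(C)C(C)(C)C)CC1 | intermediate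
8 | 4-[(3R)-3-hydroxybutyl]cyclohexane-1,3-dione | C[C@@H](O)CCC1CCC(=O)CC1=O | intermediate
9 | (2R,4aS)-2-methyl-2,3,4,4a,5,6-hexahydro-7H-chromen-7-one (H-4a cis to the methyl) | C[C@@H]1CC[C@H]2CCC(=O)C=C2O1 | intermediate
10 | furan | c1ccoc1 | starting material
11 | 2-lithiofuran | [Li]c1ccco1 | intermediate
12 | (R)-tert-butyl{[4-(furan-2-yl)butan-2-yl]oxy}dimethylsilane | C[C@@H](O[Si](C)(C)C(C)(C)C)CCc1ccco1 | intermediate
13 | 5-lithio derivative of 12 | C[C@@H](O[Si](C)(C)C(C)(C)C)CCc1ccc([Li])o1 | intermediate
14 | 5-{(3R)-3-[(tert-butyldimethylsilyl)oxy]butyl}furan-2-carbaldehyde | C[C@@H](O[Si](C)(C)C(C)(C)C)CCc1ccc(C=O)o1 | intermediate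
15 | nitromethane | C[N+](=O)[O-] | starting material
16 | 1-(5-{(3R)-3-[(tert-butyldimethylsilyl)oxy]butyl}furan-2-yl)-2-nitroethan-1-ol, both carbinol epimers | C[C@@H](O[Si](C)(C)C(C)(C)C)CCc1ccc(C(O)C[N+](=O)[O-])o1 | intermediate
17 | (R)-tert-butyldimethyl({4-[5-((E)-2-nitroethenyl)furan-2-yl]butan-2-yl}oxy)silane | C[C@@H](O[Si](C)(C)C(C)(C)C)CCc1ccc(/C=C/[N+](=O)[O-])o1 | intermediate
18 | kinetic lithium dienolate of 9 | C[C@@H]1CC[C@H]2CC=C(O[Li])C=C2O1 | intermediate
19 | lithium nitronate of the Michael adduct | C[C@@H]1CC[C@H]2CC(C(C=[N+]([O-])[O-])c3ccc(CC[C@@H](C)O[Si](C)(C)C(C)(C)C)o3)C(=O)C=C2O1.[Li+] | intermediate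
20 | (2R,4aS)-6-[1-(5-{(3R)-3-[(tert-butyldimethylsilyl)oxy]butyl}furan-2-yl)-2-nitroethyl]-2-methyl-2,3,4,4a,5,6-hexahydro-7H-chromen-7-one, epimers at ring C6 and at the furyl carbon | C[C@@H]1CC[C@H]2CC(C(C[N+](=O)[O-])c3ccc(CC[C@@H](C)O[Si](C)(C)C(C)(C)C)o3)C(=O)C=C2O1 | intermediate
21 | 2-(5-{(3R)-3-[(tert-butyldimethylsilyl)oxy]butyl}furan-2-yl)-2-[(2R,4aS)-2-methyl-7-oxo-2,3,4,4a,5,6-hexahydro-7H-chromen-6-yl]acetic acid, epimers at ring C6 and at the furyl carbon | C[C@@H]1CC[C@H]2CC(C(C(=O)O)c3ccc(CC[C@@H](C)O[Si](C)(C)C(C)(C)C)o3)C(=O)C=C2O1 | intermediate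
22 | the (2R,4aS,6S) isomer of 21 (H-6 cis to H-4a), both epimers at the furyl carbon | C[C@@H]1CC[C@H]2C[C@@H](C(C(=O)O)c3ccc(CC[C@@H](C)O[Si](C)(C)C(C)(C)C)o3)C(=O)C=C2O1 | intermediate
23 | 7-hydroxy (allylic alcohol) derivative of 22, (2R,4aS,6S), both carbinol epimers | C[C@@H]1CC[C@H]2C[C@@H](C(C(=O)O)c3ccc(CC[C@@H](C)O[Si](C)(C)C(C)(C)C)o3)C(O)C=C2O1 | intermediate
24 | 2-(5-{(3R)-3-[(tert-butyldimethylsilyl)oxy]butyl}furan-2-yl)-2-{(1R)-5-[(3R)-3-hydroxybutyl]-4-oxocyclohex-2-en-1-yl}acetic acid, epimers at ring C5 and at the furyl carbon | C[C@@H](O)CCC1C[C@@H](C(C(=O)O)c2ccc(CC[C@@H](C)O[Si](C)(C)C(C)(C)C)o2)C=CC1=O | intermediate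
25 | (3aS,7aS)-3-(5-{(3R)-3-[(tert-butyldimethylsilyl)oxy]butyl}furan-2-yl)-5-[(3R)-3-hydroxybutyl]hexahydro-1-benzofuran-2,6-dione, cis-fused, epimers at C3 and C5 | C[C@@H](O)CCC1C[C@H]2C(c3ccc(CC[C@@H](C)O[Si](C)(C)C(C)(C)C)o3)C(=O)O[C@H]2CC1=O | intermediate
26 | (3aS,7R,9aS)-3-(5-{(3R)-3-[(tert-butyldimethylsilyl)oxy]butyl}furan-2-yl)-7-methyl-3,3a,4,5,6,7,9,9a-octahydro-2H-furo[3,2-g]chromen-2-one, both C3 epimers | C[C@@H]1CCC2=C(C[C@@H]3OC(=O)C(c4ccc(CC[C@@H](C)O[Si](C)(C)C(C)(C)C)o4)[C@@H]3C2)O1 | intermediate
27 | lithium enolate of lactone 26 | C[C@@H]1CCC2=C(C[C@@H]3OC(O[Li])=C(c4ccc(CC[C@@H](C)O[Si](C)(C)C(C)(C)C)o4)[C@@H]3C2)O1 | intermediate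
28 | the (3S,3aS,7R,9aS) isomer of 26 (H-3, H-3a, H-9a all cis) | C[C@@H]1CCC2=C(C[C@@H]3OC(=O)[C@H](c4ccc(CC[C@@H](C)O[Si](C)(C)C(C)(C)C)o4)[C@@H]3C2)O1 | intermediate
29 | cis-4a,8a-dihydroxy derivative of 28 (α-hydroxy hemiketal; other centres as in 28) | C[C@@H]1CCC2(O)C(O)(C[C@@H]3OC(=O)[C@H](c4ccc(CC[C@@H](C)O[Si](C)(C)C(C)(C)C)o4)[C@@H]3C2)O1 | intermediate
30 | cordycicadin B tert-butyldimethylsilyl ether: (4S,5S,10R)-10-methyl-7-oxo decanolide cis-fused at C4–C5 to the γ-lactone, (S)-Cα bearing the 5-[(3R)-3-silyloxybutyl]furan-2-yl group | C[C@@H]1CCC(=O)C[C@@H]2[C@H](CC(=O)O1)OC(=O)[C@@H]2c1ccc(CC[C@@H](C)O[Si](C)(C)C(C)(C)C)o1 | intermediate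
31 | cordycicadin B: as 30 with the free (R)-3-hydroxybutyl side chain | C[C@@H]1CCC(=O)C[C@@H]2[C@H](CC(=O)O1)OC(=O)[C@@H]2c1ccc(CC[C@@H](C)O)o1 | target

**Step count and risks**

Total: 17 steps. Longest linear sequence: 14 steps from (R)-butane-1,3-diol (steps 1–3, then either 4–6 or 7–9, then 10–17).

Steps most likely to fail:

1. Step 16 (key step). What may go wrong: osmylation of the furan competing with that of the enol ether, hydrolysis of the enol ether before it is oxidised, or opening of the hydroxy hemiketal to the ketol so that periodate releases a hydroxy acid instead of the lactone. Fallback, setting out from 28 and returning at 30: the two events are separated. Stoichiometric osmylation (OsO4, pyridine, CH2Cl2, −40 °C, then aqueous NaHSO3) should allow the hydroxy hemiketal 29 to be isolated. Criegee cleavage with Pb(OAc)4 in dry CH2Cl2 over solid NaHCO3 at −20 °C then fragments the closed hemiketal to 30 in the absence of water. This detour makes no compound beyond the list (F0).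

2. Step 11. What may go wrong: nitrosative attack on the electron-rich furan or on C3 of the vinylogous ester instead of on the nitronate, or stalling at the nitrolic or hydroxamic acid stage. Fallback, setting out from 20 and returning at 21: the nitro group is taken to the acid in two known stages. The sodium nitronate (NaOMe, MeOH, 0 °C) is added to aqueous TiCl3 buffered with NH4OAc (reductive Nef reaction), which should give the keto aldehyde 2-(5-{(3R)-3-[(tert-butyldimethylsilyl)oxy]butyl}furan-2-yl)-2-[(2R,4aS)-2-methyl-7-oxo-2,3,4,4a,5,6-hexahydro-7H-chromen-6-yl]acetaldehyde F1. Oxidation with Ag2O (from AgNO3 and NaOH, aqueous ethanol, 0 °C), which is known to spare furans, then gives acid 21.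

3. Step 14. What may go wrong: incomplete or reversible conjugate addition, loss of the C5 configuration through dienol formation in the open enone, or silyl ether loss and furan decomposition on heating with acid. Fallback, setting out from 22 and returning at 26: the pyran is kept closed and no enone is formed. Luche reduction as in step 13 but with a pH 7 work-up keeps the allylic alcohol 23. Pyridinium p-toluenesulfonate with 4 Å sieves in CH2Cl2 at rt should ionise it to the O1-stabilised allyl cation, which the carboxyl captures at C4 to give the cis-fused allylic lactone with the enol-ether double bond still at C2=C3, F2. Under the same acid the double bond then moves to the tetrasubstituted C2=C7 position, giving 26.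

Further compounds
F0 | step 16 | none | none
F1 | step 11 | 2-(5-{(3R)-3-[(tert-butyldimethylsilyl)oxy]butyl}furan-2-yl)-2-[(2R,4aS)-2-methyl-7-oxo-2,3,4,4a,5,6-hexahydro-7H-chromen-6-yl]acetaldehyde, epimers at ring C6 and at the furyl carbon | C[C@@H]1CC[C@H]2CC(C(C=O)c3ccc(CC[C@@H](C)O[Si](C)(C)C(C)(C)C)o3)C(=O)C=C2O1
F2 | step 14 | 3,3a,4,4a,5,6,7,9a-octahydro isomer of 26 (enol-ether double bond C8a=C9, cis-fused lactone, centres as in 22, both C3 epimers) | C[C@@H]1CC[C@H]2C[C@H]3C(c4ccc(CC[C@@H](C)O[Si](C)(C)C(C)(C)C)o4)C(=O)O[C@H]3C=C2O1
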